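## The problem

The target **18**, (2S)-5,7-dihydroxy-2-(4-hydroxy-3-methoxyphenyl)-6-(2-methylbut-3-en-2-yl)chroman-4-one, has a phloroglucinol-type ring A fused through O1 and C4 to the dihydropyranone ring C, which carries the guaiacyl ring B at C2. C2 is the only stereocentre and nothing else in the molecule can direct it, so its configuration must come from a catalyst. It is also fragile, because C3 is enolisable and base opens ring C by retro-oxa-Michael reaction to an achiral open-chain enone. A temporary stereocentre at C4 could pass its configuration on to C2 through the ring, but nothing in the target can control C4 in return. The 1,1-dimethylallyl group sits on a quaternary benzylic carbon at C6 between the oxygens on C5 and C7; since C6 and C8 are hard to tell apart in a finished flavanone, it is best placed while ring A is still symmetric. Its terminal alkene excludes hydrogenolytic deprotection, and next to a free phenol it can cyclise under acid to a dihydrobenzofuran. The feature that allows a short route is that O1, C8a, C4a and C4 are the atoms of a salicylaldehyde, while C2, C3 and ring B are the atoms of 4-vinylguaiacol. Ring C is therefore the formal [4+2] adduct of a cationic ortho-quinone methide on ring A and an electron-rich styrene, in which the three oxygens of ring A stabilise the heterodiene and the para oxygen of ring B fixes the orientation.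

## Retrosynthesis

**18 from 17 (three O–Si bonds).** The phenols on C5, C7 and C4' are masked as silyl ethers in **17**. Silyl groups are preferred to benzyl ethers (the alkene would not survive hydrogenolysis) and to acetal groups (acid next to the alkene and free phenols). The forward reaction must stay close to neutral so that C2 is not epimerised through ring opening.

**17 from 15 through 16 (oxidation level of C4).** The ketone is traced back to the secondary alcohol **16** and this to the benzylic methyl ether **15**. No skeletal bond is cut; the change makes C4 an sp3 centre carrying a leaving group, which is the retron of the cycloaddition. The forward steps need a solvolysis at C4, made easy by O1, O5 and O7, and a mild oxidation. The C4 configuration is erased, so only C2 of **15** matters.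

**15 from 8, 10 and 11 (O1–C2 and C3–C4).** Both bonds that flank the C2–C3 unit are cut together. This gives the salicylaldehyde **8**, the styrene **10** and trimethyl orthoformate **11**, which supplies the C4 methoxy group by way of the acetal **12**, the methoxycarbenium ion **13** and the benzylic cation **14**. The neighbouring cuts were weighed: O1–C2 alone (oxa-Michael closure of an open-chain enone) and C2–aryl alone (conjugate arylation of a chromone). Both need a ring A acetophenone or chromone carrying the hindered tert-alkyl group, and both form one bond where this cut forms two. The precursors are a benzaldehyde and a styrene, each a few steps from commercial phenols. The forward reaction must set C2 as S under control of a chiral acid; this is the demanding point of the plan.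

**10 from 9 (O–Si).** The styrene is the silyl ether of commercial 2-methoxy-4-vinylphenol **9**. The silyl group keeps the phenol from intercepting cations and retains the para donor that directs the addition.

**8 from 7 and 7 from 6 (O–Si bonds).** In **8** the hydroxyl that becomes O1 must be free, and the two oxygens next to the tert-alkyl group must be blocked. This is the reverse of the order in which the hydroxyls of a free triol would react. The two ortho oxygens are therefore silylated before the tert-alkyl group arrives, and the less hindered one is released afterwards from **7**. The para oxygen receives a triisopropylsilyl group from phenol **6**, so that it differs clearly from the ortho tert-butyldimethylsilyl ethers. The forward desilylation must distinguish two ortho silyl ethers by the bulk of their neighbours.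

**6 from 4 (aryl C3–C quaternary bond).** The ortho-(1,1-dimethylallyl)phenol is the retron of an aromatic Claisen rearrangement of the prenyl ether **4**, with the trimethylsilyl ether **5** as a trapped intermediate. The ether is placed on the oxygen para to the formyl group for two reasons: the two ortho positions of **4** are equivalent, and the para position is occupied by the formyl group, so no Cope shift to a normal prenyl group can follow. A shift from an ortho oxygen would leave the para position open. Friedel–Crafts alkylation would give the normal prenyl group.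

**4 from 3, and 3 from 1 and 2 (O–Si and O–C bonds).** Silyl ether **4** comes from diol **3**, and this from 2,4,6-trihydroxybenzaldehyde **1** and prenyl bromide **2** by alkylation of the para hydroxyl. Both starting materials are commercial and ring A is bought ready-made.

## Roads not taken

Alternative 1: Rings A and C are taken apart together (C4–C4a, C5–C6, C7–C8, C4a–C8a and O1–C2). In the forward sense ferulic acid A1 would be activated as its thioester by a ligase, extended by chalcone synthase with three two-carbon units derived from malonic acid A2, and closed by chalcone isomerase to (2S)-homoeriodictyol A3.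
- Merits: one aqueous operation from A1 and A2, no protecting groups, and enzymatic control of C2 that the chosen plan cannot match in certainty.
- Weak points: A3 lacks the 1,1-dimethylallyl group, which would have to be introduced at C6 of a finished flavanone with three phenols and two similar nucleophilic positions. O-prenylation and sigmatropic shift on such systems can deliver the inverted group to C6 or, after a Cope shift, a normal prenyl group to C8, and the heat or Lewis acid needed endangers C2. The methoxy group also makes A1 a poorer starter for most chalcone synthases than their native substrate, and both A1 and A2 must be activated enzymatically at the cost of cofactors.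
- Comparison: this road is better for C2. The chosen plan offers instead a tert-alkyl group whose position is never a selectivity question, and ordinary laboratory reagents throughout.

Alternative 2: Only C3=C4 is cut, at the enol ether oxidation level. The acyclic diene A4, an aryl 1-arylallyl ether carrying a triethylsilyl enol ether on ring A, would be closed with second-generation Grubbs catalyst to the 4-silyloxy-2H-chromene A5. Hydrolysis of the enol ether of A5 would then give the ketone.
- Merits: C2 is set before ring closure in an allylic aryl ether, a kind of stereocentre for which asymmetric allylic etherification is established. The ring closure needs no stereocontrol and C4 arrives at the ketone level without an oxidation step.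
- Weak points: A4 requires etherification of a phenol flanked by an acyl group with a secondary, ionisable allylic partner. It carries a third terminal alkene (the vinyl of the 1,1-dimethylallyl group) that can enter cross-metathesis. Metathesis onto a 1,1-disubstituted silyl enol ether is slow and the enol ethers are hydrolytically fragile. The methoxymethyl groups of A5 must finally be removed with acid beside the alkene and free phenols.
- Comparison: the stereochemical basis of this road is firmer than the unproven relay of the chosen plan. The chosen plan offers instead a three-component assembly of ring C in one operation, no competing alkene chemistry, fewer steps and neutral final deprotection.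

Alternative 3: Ring A is built on a preformed ring C (C8–C8a, C5–C6, C7–C8 and C4a–C5). Irradiation of the diazoketone A6 in the presence of the siloxyalkyne A7 would set off Wolff rearrangement and [2+2] cycloaddition, and on warming four-electron ring opening and six-electron electrocyclisation, ending at the 7,4'-bis-O-triisopropylsilyl ether A8 of **18**.
- Merits: the position of every ring A substituent is dictated by the connectivity of A7. A8 already has the C4 ketone and the free C5 hydroxyl, and C2 could come from established asymmetric hetero-Diels–Alder chemistry.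
- Weak points: A6 is a dihydropyranone with a diazoacetyl group on its enol ether carbon and A7 is an ynol ether with a quaternary propargylic carbon; each needs several steps of its own. The photochemical step must tolerate an enone chromophore and a terminal alkene, and the electrocyclisation has to place the tert-alkyl group between two oxygens.
- Comparison: this road is superior in regiocontrol and in oxidation-state economy. The chosen plan offers instead a ring A that is bought, roughly half the number of steps and stable intermediates, at the price of a redox adjustment at C4 and an asymmetric step that is not yet known.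

Key step: step 7

## Route

Assumption: the sense of induction of the chiral acid cannot be predicted for this substrate, so the catalyst antipode that leads to (2S) is taken; both antipodes are accessible from the two enantiomers of BINOL.

Abbreviations: TBS = tert-butyldimethylsilyl, TIPS = triisopropylsilyl, BSA = N,O-bis(trimethylsilyl)acetamide, Tf = SO2CF3, TBAF = tetrabutylammonium fluoride, DDQ = 2,3-dichloro-5,6-dicyano-1,4-benzoquinone, BINOL = 1,1'-bi-2-naphthol. Locants on the benzaldehydes are C1 for the formyl-bearing carbon; flavan numbering is used from step 7 on.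

Step 1
Reactants: 1 2,4,6-trihydroxybenzaldehyde; 2 prenyl bromide (1-bromo-3-methylbut-2-ene)
Product: 3 2,6-dihydroxy-4-(3-methylbut-2-en-1-yloxy)benzaldehyde
Conditions: 2 (1.05 equiv), KHCO3 (1.2 equiv), DMF, 0 °C → rt
Reagents that add atoms: none
Why: Williamson ether synthesis; the para hydroxyl is the most acidic and cannot hydrogen-bond to the formyl group, so the mono-phenoxide made with the weak base is alkylated there, and the symmetric product makes the later sigmatropic shift regiochemically unambiguous.

Step 2
Reactants: 3 2,6-dihydroxy-4-(3-methylbut-2-en-1-yloxy)benzaldehyde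
Product: 4 2,6-bis(tert-butyldimethylsilyloxy)-4-(3-methylbut-2-en-1-yloxy)benzaldehyde
Conditions: TBSCl (2.6 equiv), imidazole (5 equiv), DMF, rt → 40 °C
Reagents that add atoms: tert-butyldimethylsilyl chloride, CC(C)(C)[Si](C)(C)Cl
Why: Standard phenol silylation through the N-silylimidazolium ion; excess reagent drives the second, hydrogen-bonded hydroxyl, and both ortho oxygens receive their silyl group before the tert-alkyl group makes one of them hard to reach.

Step 3
Reactants: 4 2,6-bis(tert-butyldimethylsilyloxy)-4-(3-methylbut-2-en-1-yloxy)benzaldehyde
Product: 6 2,6-bis(tert-butyldimethylsilyloxy)-4-hydroxy-3-(2-methylbut-3-en-2-yl)benzaldehyde, via trimethylsilyl ether 5 (not isolated)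
Conditions: BSA (2 equiv), PhNEt2, 190 °C (sealed tube); then aqueous citric acid, THF, rt
Reagents that add atoms: none
Why: Aromatic Claisen rearrangement; the [3,3] shift delivers the inverted allyl unit to C3 (equivalent to C5), the formyl group blocks the para position so no Cope shift can follow, and BSA silylates the new phenol in the flask so that neither abnormal Claisen isomerisation nor dihydrobenzofuran formation can start from it; the trimethylsilyl ether is hydrolysed on work-up.

Step 4
Reactants: 6 2,6-bis(tert-butyldimethylsilyloxy)-4-hydroxy-3-(2-methylbut-3-en-2-yl)benzaldehyde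
Product: 7 2,6-bis(tert-butyldimethylsilyloxy)-3-(2-methylbut-3-en-2-yl)-4-(triisopropylsilyloxy)benzaldehyde
Conditions: TIPSOTf (1.3 equiv), 2,6-lutidine (2 equiv), CH2Cl2, 0 °C → rt
Reagents that add atoms: triisopropylsilyl triflate, CC(C)[Si](C(C)C)(C(C)C)OS(=O)(=O)C(F)(F)F
Why: Silylation with a silyl triflate and a hindered base handles a phenol with one tert-alkyl neighbour; the triisopropylsilyl group makes this para ether much slower to cleave than the ortho TBS ethers and later shields the adjacent aromatic CH.

Step 5
Reactants: 7 2,6-bis(tert-butyldimethylsilyloxy)-3-(2-methylbut-3-en-2-yl)-4-(triisopropylsilyloxy)benzaldehyde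
Product: 8 2-(tert-butyldimethylsilyloxy)-6-hydroxy-3-(2-methylbut-3-en-2-yl)-4-(triisopropylsilyloxy)benzaldehyde
Conditions: K2CO3 (0.2 equiv), MeOH/THF (1:1), −10 °C; AcOH quench
Reagents that add atoms: none
Why: Base-catalysed methanolysis of an aryl silyl ether; TBS ethers ortho to a formyl group cleave much faster than the bulkier para TIPS ether, the TBS group on O6 has only a hydrogen neighbour whereas that on O2 is buttressed by the tert-alkyl group, and the phenoxide set free is conjugated with the aldehyde and slows a second cleavage.

Step 6
Reactants: 9 2-methoxy-4-vinylphenol (4-vinylguaiacol)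
Product: 10 tert-butyl(2-methoxy-4-vinylphenoxy)dimethylsilane
Conditions: TBSCl (1.2 equiv), imidazole (2 equiv), CH2Cl2, rt
Reagents that add atoms: tert-butyldimethylsilyl chloride, CC(C)(C)[Si](C)(C)Cl
Why: Standard silylation of an unhindered phenol; the silyl ether keeps the para oxygen as a donor but stops it from acting as a nucleophile in step 7.

Step 7
Reactants: 8 2-(tert-butyldimethylsilyloxy)-6-hydroxy-3-(2-methylbut-3-en-2-yl)-4-(triisopropylsilyloxy)benzaldehyde; 10 tert-butyl(2-methoxy-4-vinylphenoxy)dimethylsilane; 11 trimethyl orthoformate
Product: 15 (2S,4S)-5-(tert-butyldimethylsilyloxy)-2-[4-(tert-butyldimethylsilyloxy)-3-methoxyphenyl]-4-methoxy-6-(2-methylbut-3-en-2-yl)-7-(triisopropylsilyloxy)chromane, via dimethyl acetal 12 (not isolated), via methoxycarbenium ion 13 (not isolated), via benzylic cation 14 (not isolated)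
Conditions: chiral imidodiphosphorimidate acid HN[P(=NTf)(Ar2-BINOLate)]2 (Ar = 3,5-(CF3)2C6H3; 5 mol %), 11 (1.5 equiv), 10 (2 equiv, slow addition), 5 Å molecular sieves, CH2Cl2, −60 → −30 °C; Et3N quench
Reagents that add atoms: none
Why: Proposed new method: the acid converts 8 and 11 into acetal 12 and ionises it to the 2-hydroxyaryl methoxycarbenium ion 13 (a protonated 4-methoxy-ortho-quinone methide), which stays bound to the confined chiral anion through the hydrogen bond of the free hydroxyl. The terminal carbon of styrene 10 attacks the carbenium carbon (C3–C4), because only this orientation places the charge of 14 on the benzylic carbon conjugated with the para silyloxy group; the vinyl group on the quaternary carbon of 8 is far less nucleophilic and should not compete. The phenol oxygen then captures the benzylic cation (O1–C2) in a six-membered exo-type closure through a chair-like arrangement with the aryl group pseudo-equatorial, so ring C closes stepwise as a formal inverse-demand hetero-Diels–Alder reaction and the 2,4-cis isomer is expected. C4 is set by the face of 13 that the anion leaves open to the styrene (catalyst control), and C2 by the cis closure inside the same ion pair (relay from C4, possibly reinforced by the anion); since C4 is later erased, the real requirement is S at C2. The closest known reactions are the achiral acid-catalysed three-component union of salicylaldehydes, orthoformates and styrenes to 2-aryl-4-alkoxychromans and the chiral phosphoric acid-catalysed [4+2] reactions of ortho-quinone methides with styrenes; the enantioselective acetal-derived variant has not been shown. The site of closure is fixed by the silyl ether on O5, which leaves the C8a hydroxyl as the only nucleophile, and the bulky silyl ether on O7 shields C8 against Friedel–Crafts attack by 13. The three oxygens of ring A should make ionisation of 12 possible at low temperature, which limits acid-induced oligomerisation of 10 and reopening of the C2–O1 bond of 15.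

Step 8
Reactants: 15 (2S,4S)-5-(tert-butyldimethylsilyloxy)-2-[4-(tert-butyldimethylsilyloxy)-3-methoxyphenyl]-4-methoxy-6-(2-methylbut-3-en-2-yl)-7-(triisopropylsilyloxy)chromane
Product: 16 (2S)-5-(tert-butyldimethylsilyloxy)-2-[4-(tert-butyldimethylsilyloxy)-3-methoxyphenyl]-6-(2-methylbut-3-en-2-yl)-7-(triisopropylsilyloxy)chroman-4-ol (C4 epimers)
Conditions: TsOH·H2O (0.1 equiv), acetone/H2O (5:1), 0 °C → rt
Reagents that add atoms: water, O
Why: Unimolecular solvolysis of a benzylic ether; ionisation at C4 is assisted by O1, O5 and O7, water in large excess captures the cation, the C4 configuration is irrelevant, C2 is not involved, and aryl silyl ethers tolerate dilute aqueous acid.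

Step 9
Reactants: 16 (2S)-5-(tert-butyldimethylsilyloxy)-2-[4-(tert-butyldimethylsilyloxy)-3-methoxyphenyl]-6-(2-methylbut-3-en-2-yl)-7-(triisopropylsilyloxy)chroman-4-ol
Product: 17 (2S)-5-(tert-butyldimethylsilyloxy)-2-[4-(tert-butyldimethylsilyloxy)-3-methoxyphenyl]-6-(2-methylbut-3-en-2-yl)-7-(triisopropylsilyloxy)chroman-4-one
Conditions: Dess–Martin periodinane (1.3 equiv), NaHCO3, CH2Cl2, 0 °C → rt
Reagents that add atoms: none
Why: Dess–Martin oxidation of a secondary benzylic alcohol; both C4 epimers converge on the ketone, and the buffered, non-basic medium leaves the silyl ethers, the alkene and C2 untouched.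

Step 10
Reactants: 17 (2S)-5-(tert-butyldimethylsilyloxy)-2-[4-(tert-butyldimethylsilyloxy)-3-methoxyphenyl]-6-(2-methylbut-3-en-2-yl)-7-(triisopropylsilyloxy)chroman-4-one
Product: 18 (2S)-5,7-dihydroxy-2-(4-hydroxy-3-methoxyphenyl)-6-(2-methylbut-3-en-2-yl)chroman-4-one
Conditions: TBAF (4 equiv), AcOH (4 equiv), THF, 0 °C → rt
Reagents that add atoms: none
Why: Fluoride-mediated cleavage of the three aryl silyl ethers; acetic acid protonates the phenoxides as they form and buffers the fluoride, so the retro-oxa-Michael ring opening that would racemise C2 should not be triggered.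

## Compound list

1 | 2,4,6-trihydroxybenzaldehyde | O=Cc1c(O)cc(O)cc1O | starting material
2 | prenyl bromide (1-bromo-3-methylbut-2-ene) | CC(C)=CCBr | starting material
3 | 2,6-dihydroxy-4-(3-methylbut-2-en-1-yloxy)benzaldehyde | O=Cc1c(O)cc(OCC=C(C)C)cc1O | intermediate
4 | 2,6-bis(tert-butyldimethylsilyloxy)-4-(3-methylbut-2-en-1-yloxy)benzaldehyde | O=Cc1c(O[Si](C)(C)C(C)(C)C)cc(OCC=C(C)C)cc1O[Si](C)(C)C(C)(C)C | intermediate
5 | 2,6-bis(tert-butyldimethylsilyloxy)-3-(2-methylbut-3-en-2-yl)-4-(trimethylsilyloxy)benzaldehyde (not isolated) | O=Cc1c(O[Si](C)(C)C(C)(C)C)cc(O[Si](C)(C)C)c(C(C)(C)C=C)c1O[Si](C)(C)C(C)(C)C | intermediate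
6 | 2,6-bis(tert-butyldimethylsilyloxy)-4-hydroxy-3-(2-methylbut-3-en-2-yl)benzaldehyde | O=Cc1c(O[Si](C)(C)C(C)(C)C)cc(O)c(C(C)(C)C=C)c1O[Si](C)(C)C(C)(C)C | intermediate
7 | 2,6-bis(tert-butyldimethylsilyloxy)-3-(2-methylbut-3-en-2-yl)-4-(triisopropylsilyloxy)benzaldehyde | O=Cc1c(O[Si](C)(C)C(C)(C)C)cc(O[Si](C(C)C)(C(C)C)C(C)C)c(C(C)(C)C=C)c1O[Si](C)(C)C(C)(C)C | intermediate
8 | 2-(tert-butyldimethylsilyloxy)-6-hydroxy-3-(2-methylbut-3-en-2-yl)-4-(triisopropylsilyloxy)benzaldehyde | O=Cc1c(O)cc(O[Si](C(C)C)(C(C)C)C(C)C)c(C(C)(C)C=C)c1O[Si](C)(C)C(C)(C)C | intermediate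
9 | 2-methoxy-4-vinylphenol (4-vinylguaiacol) | C=Cc1ccc(O)c(OC)c1 | starting material
10 | tert-butyl(2-methoxy-4-vinylphenoxy)dimethylsilane | C=Cc1ccc(O[Si](C)(C)C(C)(C)C)c(OC)c1 | intermediate
11 | trimethyl orthoformate | COC(OC)OC | starting material
12 | dimethyl acetal of 8 (not isolated) | COC(OC)c1c(O)cc(O[Si](C(C)C)(C(C)C)C(C)C)c(C(C)(C)C=C)c1O[Si](C)(C)C(C)(C)C | intermediate
13 | 2-hydroxyaryl methoxycarbenium ion derived from 12, cation of the ion pair with the catalyst anion (not isolated) | C[O+]=Cc1c(O)cc(O[Si](C(C)C)(C(C)C)C(C)C)c(C(C)(C)C=C)c1O[Si](C)(C)C(C)(C)C | intermediate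
14 | open-chain benzylic cation, S at the methoxy-bearing carbon (not isolated) | C=CC(C)(C)c1c(O[Si](C(C)C)(C(C)C)C(C)C)cc(O)c(c1O[Si](C)(C)C(C)(C)C)[C@@H](OC)C[CH+]c1ccc(O[Si](C)(C)C(C)(C)C)c(OC)c1 | intermediate
15 | (2S,4S)-5-(tert-butyldimethylsilyloxy)-2-[4-(tert-butyldimethylsilyloxy)-3-methoxyphenyl]-4-methoxy-6-(2-methylbut-3-en-2-yl)-7-(triisopropylsilyloxy)chromane (2,4-cis) | C=CC(C)(C)c1c(O[Si](C(C)C)(C(C)C)C(C)C)cc2c(c1O[Si](C)(C)C(C)(C)C)[C@@H](OC)C[C@@H](c1ccc(O[Si](C)(C)C(C)(C)C)c(OC)c1)O2 | intermediate
16 | (2S)-5-(tert-butyldimethylsilyloxy)-2-[4-(tert-butyldimethylsilyloxy)-3-methoxyphenyl]-6-(2-methylbut-3-en-2-yl)-7-(triisopropylsilyloxy)chroman-4-ol, C4 epimers | C=CC(C)(C)c1c(O[Si](C(C)C)(C(C)C)C(C)C)cc2c(c1O[Si](C)(C)C(C)(C)C)C(O)C[C@@H](c1ccc(O[Si](C)(C)C(C)(C)C)c(OC)c1)O2 | intermediate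
17 | (2S)-5-(tert-butyldimethylsilyloxy)-2-[4-(tert-butyldimethylsilyloxy)-3-methoxyphenyl]-6-(2-methylbut-3-en-2-yl)-7-(triisopropylsilyloxy)chroman-4-one | C=CC(C)(C)c1c(O[Si](C(C)C)(C(C)C)C(C)C)cc2c(c1O[Si](C)(C)C(C)(C)C)C(=O)C[C@@H](c1ccc(O[Si](C)(C)C(C)(C)C)c(OC)c1)O2 | intermediate
18 | (2S)-5,7-dihydroxy-2-(4-hydroxy-3-methoxyphenyl)-6-(2-methylbut-3-en-2-yl)chroman-4-one | C=CC(C)(C)c1c(O)cc2c(c1O)C(=O)C[C@@H](c1ccc(O)c(OC)c1)O2 | target

## Step count and least certain steps

Total: 10 steps. Longest linear sequence: 9 steps (steps 1–5 and 7–10); step 6 is the one-step side branch.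

**Step 7 (key step, proposed new method).**
- Poor enantiofacial discrimination in the C–C bond formation, or a ring closure that does not pass the C4 configuration on to C2, would erode the enantiomeric purity at C2.
- Acid-induced oligomerisation of the styrene, or reopening of the C2–O1 bond of the product, would lower yield and purity.
- Fallback by known chemistry, from 8, 10 and 11, returning at 17: the three components are joined with the achiral Lewis acid Sc(OTf)3 in CH2Cl2 to the racemic 4-methoxyflavan F1. The conditions of step 8 give the racemic flavan-4-ol F2 and Dess–Martin oxidation gives the racemic flavanone F3. Kinetic resolution by asymmetric transfer hydrogenation follows, with RuCl[(R,R)-TsDPEN](p-cymene) or its antipode and HCO2H/Et3N, the hand chosen so that the 2R enantiomer is reduced to the cis-(2R,4R)-flavan-4-ol F4. Unreduced (2S)-17 is separated by chromatography and enters step 10. At most half of the material is retained.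

**Step 5.**
- Insufficient discrimination between the two ortho silyl ethers, or silyl transfer between the phenols under base, would give the isomeric salicylaldehyde with the wrong hydroxyl free.
- Fallback from 7, returning at 8: both ortho silyl ethers are removed (K2CO3, MeOH, rt) to 2,6-dihydroxy-3-(2-methylbut-3-en-2-yl)-4-(triisopropylsilyloxy)benzaldehyde F5. The unhindered hydroxyl is acetylated (Ac2O, pyridine, CH2Cl2, −20 °C) to the monoacetate F6. The remaining hydroxyl beside the tert-alkyl group is silylated with TBSOTf and 2,6-lutidine to the acetoxy silyl ether F7. Methanolysis of the aryl acetate (K2CO3, MeOH, −20 °C) then gives 8. Selective removal is replaced by selective temporary protection.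

**Step 3.**
- Thermal loss of the prenyl group, silyl migration at 190 °C or incomplete trapping of the new phenol (leading to abnormal Claisen isomerisation or cyclisation onto the alkene) would lower the yield of 6.
- Fallback from 3, returning at 8: the rearrangement is run before the robust silyl groups are in place. Diol 3 is heated with excess BSA in PhNEt2; the bis(trimethylsilyl) ether F8 formed in the flask rearranges and is trapped as the tris(trimethylsilyl) ether F9. Acidic work-up gives 2,4,6-trihydroxy-3-(2-methylbut-3-en-2-yl)benzaldehyde F10. TIPSOTf (1 equiv) and 2,6-lutidine at −78 °C silylate the para hydroxyl, the only one without a hydrogen bond to the formyl group, to the diol F5. The sequence then continues through the monoacetate F6 and the acetoxy silyl ether F7 to 8 as described for step 5.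

**Step 8.**
- Elimination of the C4 cation to the 2H-chromene, or Friedel–Crafts capture of the cation by ring A of a second molecule, would compete with hydration.
- Fallback from 15, returning at 17 without an isolated intermediate: direct oxidative cleavage of the benzylic methyl ether with DDQ in CH2Cl2/H2O. Hydride abstraction from C4 and hydrolysis of the resulting oxocarbenium ion give the ketone, so no free C4 cation or alcohol is involved.

**Step 1.**
- Alkylation at an ortho oxygen, at ring carbon or twice would reduce the yield of the mono-ether.
- Fallback from 1, returning at 3: Mitsunobu reaction with 3-methylbut-2-en-1-ol, PPh3 and diisopropyl azodicarboxylate in THF at 0 °C. No free phenoxide is present, so C-alkylation is avoided, and the most acidic, non-chelated hydroxyl should react.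

## Further compounds

F1 | step 7 | racemic 5-(tert-butyldimethylsilyloxy)-2-[4-(tert-butyldimethylsilyloxy)-3-methoxyphenyl]-4-methoxy-6-(2-methylbut-3-en-2-yl)-7-(triisopropylsilyloxy)chromane (racemate, so no descriptors are written) | C=CC(C)(C)c1c(O[Si](C(C)C)(C(C)C)C(C)C)cc2c(c1O[Si](C)(C)C(C)(C)C)C(OC)CC(c1ccc(O[Si](C)(C)C(C)(C)C)c(OC)c1)O2
F2 | step 7 | racemic 5-(tert-butyldimethylsilyloxy)-2-[4-(tert-butyldimethylsilyloxy)-3-methoxyphenyl]-6-(2-methylbut-3-en-2-yl)-7-(triisopropylsilyloxy)chroman-4-ol (racemate, C4 epimers) | C=CC(C)(C)c1c(O[Si](C(C)C)(C(C)C)C(C)C)cc2c(c1O[Si](C)(C)C(C)(C)C)C(O)CC(c1ccc(O[Si](C)(C)C(C)(C)C)c(OC)c1)O2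
F3 | step 7 | racemic 5-(tert-butyldimethylsilyloxy)-2-[4-(tert-butyldimethylsilyloxy)-3-methoxyphenyl]-6-(2-methylbut-3-en-2-yl)-7-(triisopropylsilyloxy)chroman-4-one | C=CC(C)(C)c1c(O[Si](C(C)C)(C(C)C)C(C)C)cc2c(c1O[Si](C)(C)C(C)(C)C)C(=O)CC(c1ccc(O[Si](C)(C)C(C)(C)C)c(OC)c1)O2
F4 | step 7 | (2R,4R)-5-(tert-butyldimethylsilyloxy)-2-[4-(tert-butyldimethylsilyloxy)-3-methoxyphenyl]-6-(2-methylbut-3-en-2-yl)-7-(triisopropylsilyloxy)chroman-4-ol (2,4-cis) | C=CC(C)(C)c1c(O[Si](C(C)C)(C(C)C)C(C)C)cc2c(c1O[Si](C)(C)C(C)(C)C)[C@H](O)C[C@H](c1ccc(O[Si](C)(C)C(C)(C)C)c(OC)c1)O2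
F5 | step 5 | 2,6-dihydroxy-3-(2-methylbut-3-en-2-yl)-4-(triisopropylsilyloxy)benzaldehyde | O=Cc1c(O)cc(O[Si](C(C)C)(C(C)C)C(C)C)c(C(C)(C)C=C)c1O
F6 | step 5 | 2-formyl-3-hydroxy-4-(2-methylbut-3-en-2-yl)-5-(triisopropylsilyloxy)phenyl acetate | CC(=O)Oc1cc(O[Si](C(C)C)(C(C)C)C(C)C)c(C(C)(C)C=C)c(O)c1C=O
F7 | step 5 | 3-(tert-butyldimethylsilyloxy)-2-formyl-4-(2-methylbut-3-en-2-yl)-5-(triisopropylsilyloxy)phenyl acetate | CC(=O)Oc1cc(O[Si](C(C)C)(C(C)C)C(C)C)c(C(C)(C)C=C)c(O[Si](C)(C)C(C)(C)C)c1C=O
F8 | step 3 | 4-(3-methylbut-2-en-1-yloxy)-2,6-bis(trimethylsilyloxy)benzaldehyde | O=Cc1c(O[Si](C)(C)C)cc(OCC=C(C)C)cc1O[Si](C)(C)C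
F9 | step 3 | 3-(2-methylbut-3-en-2-yl)-2,4,6-tris(trimethylsilyloxy)benzaldehyde | O=Cc1c(O[Si](C)(C)C)cc(O[Si](C)(C)C)c(C(C)(C)C=C)c1O[Si](C)(C)C
F10 | step 3 | 2,4,6-trihydroxy-3-(2-methylbut-3-en-2-yl)benzaldehyde | O=Cc1c(O)cc(O)c(C(C)(C)C=C)c1O
F0 | step 8 | none | none
F0 | step 1 | none | none
A1 | alternative 1 | ferulic acid | COc1cc(/C=C/C(=O)O)ccc1O
A2 | alternative 1 | malonic acid | O=C(O)CC(=O)O
A3 | alternative 1 | (2S)-homoeriodictyol | O=C1C[C@@H](c2ccc(O)c(OC)c2)Oc2cc(O)cc(O)c21
A4 | alternative 2 | (S)-configured acyclic diene: aryl 1-arylallyl ether with a triethylsilyl enol ether on ring A | C=CC(C)(C)c1c(OCOC)cc(O[C@@H](C=C)c2ccc(OCOC)c(OC)c2)c(C(=C)O[Si](CC)(CC)CC)c1O[Si](CC)(CC)CC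
A5 | alternative 2 | protected (S)-2-aryl-4-(triethylsilyloxy)-2H-chromene | C=CC(C)(C)c1c(OCOC)cc2c(c1O[Si](CC)(CC)CC)C(O[Si](CC)(CC)CC)=C[C@@H](c1ccc(OCOC)c(OC)c1)O2
A6 | alternative 3 | (S)-6-(diazoacetyl)-2-[3-methoxy-4-(triisopropylsilyloxy)phenyl]-2,3-dihydro-4H-pyran-4-one | [N-]=[N+]=CC(=O)C1=CC(=O)C[C@@H](c2ccc(O[Si](C(C)C)(C(C)C)C(C)C)c(OC)c2)O1
A7 | alternative 3 | (3,3-dimethylpent-4-en-1-yn-1-yloxy)triisopropylsilane | C=CC(C)(C)C#CO[Si](C(C)C)(C(C)C)C(C)C
A8 | alternative 3 | 7,4'-bis-O-triisopropylsilyl ether of the target | C=CC(C)(C)c1c(O[Si](C(C)C)(C(C)C)C(C)C)cc2c(c1O)C(=O)C[C@@H](c1ccc(O[Si](C(C)C)(C(C)C)C(C)C)c(OC)c1)O2
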